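**Plan**

- Cuts, in retrosynthetic order: (a) the exocyclic N–C bond between the imidazole 2-amino nitrogen and C4 of 1-methylparabanic acid; (b) in the 2,5-dihydroxy-3,4-dimethoxyphenyl ring, the C5(OH)–C6(H) bond (6π closure of a dienylketene), then the C1–C2(OH) bond (alkenyllithium onto a squarate carbonyl); (c) the imidazole N1–C2/C2–N3 and N3–C4 bonds (cyanamide plus α-aminoketone); (d) the ketone C–CH2Ar bond (Weinreb amide plus benzylic Grignard reagent) and the Cα–CH2 bond of a sarcosine ester (enolate plus 2,3-dibromopropene).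
- Enabling feature: aryl carbons C2(OH), C3(OMe), C4(OMe), C5(OH) are four contiguous oxygen-bearing carbons, i.e. the four ring carbons of dimethyl squarate; C1 (bearing the imidazolylmethyl group) and C6–H are the two carbons of a 1,1-disubstituted alkene.
- Forward order: the chain is joined in steps 1–3, the imidazole ring closes in step 4, the benzene ring is built on it by cyclobutenone ring expansion (steps 6–7), and the imidazolidinedione ring is attached ready-made in step 9; the anisole ring is bought.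
- Stereochemistry: the target has no stereocentre; the α-amino carbon of 4, 5, 7, 8 and the carbinol carbon of 14 are racemic and become sp2 in steps 4 and 7.

Key step: step 7

Assumption: 1-methylparabanic acid, methyl N-Boc-sarcosinate and 4-methoxybenzylmagnesium chloride (THF solution) are taken as purchasable; the 2-amino group is carried as a single Boc carbamate whose N–H is lithiated before the bromine–lithium exchange.

**Route**

Step 1
Reactants: 1 methyl N-(tert-butoxycarbonyl)-N-methylglycinate; 2 2,3-dibromopropene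
Product: 4 methyl 4-bromo-2-[(tert-butoxycarbonyl)(methyl)amino]pent-4-enoate (racemic), via lithium enolate 3 (not isolated)
Conditions: LiN(SiMe3)2 (1.1 equiv), THF, −78 °C; then 2 (1.3 equiv), −78 → −30 °C; aqueous work-up
Reagents that add atoms: none
Why: Lithium ester-enolate alkylation in which the allylic C–Br of 2 is displaced (SN2) while its vinylic C–Br is inert; the new α-stereocentre forms racemic and is erased in step 4.

Step 2
Reactants: 4 methyl 4-bromo-2-[(tert-butoxycarbonyl)(methyl)amino]pent-4-enoate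
Product: 5 tert-butyl N-{4-bromo-1-[methoxy(methyl)amino]-1-oxopent-4-en-2-yl}-N-methylcarbamate (racemic)
Conditions: MeNHOMe·HCl (1.5 equiv), i-PrMgCl (3.0 equiv), THF, −20 → 0 °C; cold 1 M HCl quench
Reagents that add atoms: N,O-dimethylhydroxylamine hydrochloride, Cl.CNOC
Why: Direct ester-to-Weinreb-amide aminolysis by the chloromagnesium amide of N,O-dimethylhydroxylamine, which at this temperature should leave the carbamate and the unactivated alkenyl bromide untouched.

Step 3
Reactants: 5 tert-butyl N-{4-bromo-1-[methoxy(methyl)amino]-1-oxopent-4-en-2-yl}-N-methylcarbamate; 6 4-methoxybenzylmagnesium chloride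
Product: 7 tert-butyl N-[5-bromo-1-(4-methoxyphenyl)-2-oxohex-5-en-3-yl]-N-methylcarbamate (racemic)
Conditions: 6 (1.5 equiv), THF, 0 °C; cold 1 M HCl quench
Reagents that add atoms: none
Why: Weinreb ketone synthesis; the magnesium-chelated tetrahedral adduct persists until the acidic quench, so the benzylic Grignard reagent adds only once, as is established for N-Boc-N-methyl amino acid Weinreb amides.

Step 4
Reactants: 7 tert-butyl N-[5-bromo-1-(4-methoxyphenyl)-2-oxohex-5-en-3-yl]-N-methylcarbamate
Product: 9 2-amino-5-(2-bromoprop-2-en-1-yl)-4-(4-methoxybenzyl)-1-methylimidazole, via aminoketone hydrochloride 8 (not isolated)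
Conditions: 4 M HCl in 1,4-dioxane, rt; evaporate; H2NCN (5 equiv), EtOH/H2O, pH 4.5 (NaOH), 95 °C; then NaOH to pH 10
Reagents that add atoms: cyanamide, NC#N
Why: Boc acidolysis followed by the classical α-aminoketone–cyanamide condensation (guanylation of the secondary amine, then cyclodehydration onto the ketone) should give the aromatic 2-aminoimidazole with N-methyl at N1, the anisylmethyl ketone carbon as C4 and the former stereocentre as C5.

Step 5
Reactants: 9 2-amino-5-(2-bromoprop-2-en-1-yl)-4-(4-methoxybenzyl)-1-methylimidazole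
Product: 10 tert-butyl N-[5-(2-bromoprop-2-en-1-yl)-4-(4-methoxybenzyl)-1-methylimidazol-2-yl]carbamate
Conditions: Boc2O (1.05 equiv), Et3N, DMAP (cat.), THF, rt → 50 °C
Reagents that add atoms: di-tert-butyl dicarbonate, CC(C)(C)OC(=O)OC(=O)OC(C)(C)C
Why: Carbamoylation of the 2-aminoimidazole, in which DMAP-mediated acyl transfer should funnel any ring-N carbamate to the exocyclic carbamate that keeps the imidazole aromatic; a single Boc group is chosen because its N–H can be lithiated to an anion that resists organolithium attack.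

Step 6
Reactants: 10 tert-butyl N-[5-(2-bromoprop-2-en-1-yl)-4-(4-methoxybenzyl)-1-methylimidazol-2-yl]carbamate; 11 dimethyl squarate
Product: 14 tert-butyl N-{5-[2-(1-hydroxy-2,3-dimethoxy-4-oxocyclobut-2-en-1-yl)prop-2-en-1-yl]-4-(4-methoxybenzyl)-1-methylimidazol-2-yl}carbamate (racemic), via N-lithio carbamate 12 (not isolated), via C,N-dilithio species 13 (not isolated)
Conditions: MeLi (1.05 equiv), THF, −78 °C; t-BuLi (2.1 equiv), −78 °C; cannulate into 11 (1.3 equiv), THF, −78 °C; AcOH (2.5 equiv) in THF, −78 °C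
Reagents that add atoms: none
Why: N–H deprotonation, then bromine–lithium exchange at the alkenyl bromide (the second equivalent of t-BuLi destroys the tert-butyl bromide), then 1,2-addition of the alkenyllithium to one carbonyl of the squarate ester at −78 °C, the standard entry to 4-alkenyl-4-hydroxycyclobutenones; the carbinol stereocentre forms racemic and vanishes in step 7.

Step 7
Reactants: 14 tert-butyl N-{5-[2-(1-hydroxy-2,3-dimethoxy-4-oxocyclobut-2-en-1-yl)prop-2-en-1-yl]-4-(4-methoxybenzyl)-1-methylimidazol-2-yl}carbamate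
Product: 17 tert-butyl N-{5-[(2,5-dihydroxy-3,4-dimethoxyphenyl)methyl]-4-(4-methoxybenzyl)-1-methylimidazol-2-yl}carbamate, via dienylketene 15 (not isolated), via cyclohexadienone 16 (not isolated)
Conditions: degassed PhMe, 110 °C, Ar
Reagents that add atoms: none
Why: Heating should open the cyclobutenone by conrotatory 4π electrocyclic cleavage of the bond between the carbonyl carbon and the carbinol carbon, giving the (Z)-dienylketene 15 in which the hydroxyl has rotated outward and the propenyl unit lies cis to the ketene. Disrotatory 6π electrocyclisation then joins the ketene carbon to the terminal methylene, the only new skeletal C–C bond (future C5–OH carbon to future C6–H), giving cyclohexa-2,4-dienone 16, which enolises to the hydroquinone. The closest known reaction type is the Moore-type thermal ring expansion of 4-alkenyl-4-hydroxycyclobutenones from squarate esters to hydroquinones. The benzene ring closes in a 6π-electrocyclic mode from a 1,3,5-hexatriene whose termini are the ketene carbon and the alkene CH2; no stereocentre is created and the racemic carbinol centre of 14 is destroyed. The step needs outward torquoselectivity of the hydroxyl, which is the inherent preference of an oxygen donor at the sp3 carbon, and the pentasubstitution pattern follows from connectivity alone: squarate supplies the two methoxy and two hydroxyl carbons, the 1,1-disubstituted alkene supplies C6–H and the carbon bearing the imidazolylmethyl group. Neutral, oxygen-free heating should spare the carbamate and the imidazole and keep the hydroquinone from oxidising to the quinone.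

Step 8
Reactants: 17 tert-butyl N-{5-[(2,5-dihydroxy-3,4-dimethoxyphenyl)methyl]-4-(4-methoxybenzyl)-1-methylimidazol-2-yl}carbamate
Product: 18 2-amino-5-[(2,5-dihydroxy-3,4-dimethoxyphenyl)methyl]-4-(4-methoxybenzyl)-1-methylimidazole
Conditions: 4 M HCl in 1,4-dioxane, MeOH, 0 °C → rt, Ar; then degassed aq. NaHCO3
Reagents that add atoms: none
Why: Acidolysis of the tert-butyl carbamate, with chloride and the ethereal solvent intercepting the tert-butyl cation so the electron-rich arenes are not alkylated; exclusion of air keeps the hydroquinone reduced.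

Step 9
Reactants: 18 2-amino-5-[(2,5-dihydroxy-3,4-dimethoxyphenyl)methyl]-4-(4-methoxybenzyl)-1-methylimidazole; 19 1-methylparabanic acid
Product: 23 naamidine E, via bis-silyl ether 20 (not isolated), via silyl imidate 21 (not isolated), via bis-silyl naamidine E 22 (not isolated)
Conditions: 18, BSA [N,O-bis(trimethylsilyl)acetamide, 3 equiv], MeCN, 60 °C; separately 19, BSA (2 equiv), MeCN, 80 °C; combine, PhMe, 110 °C, Ar; then MeOH, rt
Reagents that add atoms: none
Why: Silylation converts the N–H-flanked C4 carbonyl of 1-methylparabanic acid into an O-silyl imidate, which the exocyclic amine attacks by addition–elimination with loss of silanolate to leave the amidine of the dehydrohydantoin, the established silyl-mediated condensation for naamidine head groups; the phenols travel as trimethylsilyl ethers and are released by methanol.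

**Compound list**

1 | methyl N-(tert-butoxycarbonyl)-N-methylglycinate | COC(=O)CN(C)C(=O)OC(C)(C)C | starting material
2 | 2,3-dibromopropene | C=C(Br)CBr | starting material
3 | lithium enolate of 1 (drawn with OLi cis to nitrogen; the geometry has no consequence) | [Li]O/C(OC)=C\N(C)C(=O)OC(C)(C)C | intermediate
4 | methyl 4-bromo-2-[(tert-butoxycarbonyl)(methyl)amino]pent-4-enoate (racemic) | COC(=O)C(CC(Br)=C)N(C)C(=O)OC(C)(C)C | intermediate
5 | tert-butyl N-{4-bromo-1-[methoxy(methyl)amino]-1-oxopent-4-en-2-yl}-N-methylcarbamate (racemic) | CON(C)C(=O)C(CC(Br)=C)N(C)C(=O)OC(C)(C)C | intermediate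
6 | 4-methoxybenzylmagnesium chloride | COc1ccc(C[Mg]Cl)cc1 | starting material
7 | tert-butyl N-[5-bromo-1-(4-methoxyphenyl)-2-oxohex-5-en-3-yl]-N-methylcarbamate (racemic) | COc1ccc(CC(=O)C(CC(Br)=C)N(C)C(=O)OC(C)(C)C)cc1 | intermediate
8 | 5-bromo-1-(4-methoxyphenyl)-3-(methylamino)hex-5-en-2-one hydrochloride (racemic) | COc1ccc(CC(=O)C(CC(Br)=C)NC)cc1.Cl | intermediate
9 | 2-amino-5-(2-bromoprop-2-en-1-yl)-4-(4-methoxybenzyl)-1-methylimidazole | COc1ccc(Cc2nc(N)n(C)c2CC(Br)=C)cc1 | intermediate
10 | tert-butyl N-[5-(2-bromoprop-2-en-1-yl)-4-(4-methoxybenzyl)-1-methylimidazol-2-yl]carbamate | COc1ccc(Cc2nc(NC(=O)OC(C)(C)C)n(C)c2CC(Br)=C)cc1 | intermediate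
11 | dimethyl squarate (3,4-dimethoxycyclobut-3-ene-1,2-dione) | COC1=C(OC)C(=O)C1=O | starting material
12 | N-lithio derivative of carbamate 10 | COc1ccc(Cc2nc(N([Li])C(=O)OC(C)(C)C)n(C)c2CC(Br)=C)cc1 | intermediate
13 | C,N-dilithio species (N-lithio carbamate, 2-lithioprop-2-en-1-yl side chain) | COc1ccc(Cc2nc(N([Li])C(=O)OC(C)(C)C)n(C)c2CC([Li])=C)cc1 | intermediate
14 | tert-butyl N-{5-[2-(1-hydroxy-2,3-dimethoxy-4-oxocyclobut-2-en-1-yl)prop-2-en-1-yl]-4-(4-methoxybenzyl)-1-methylimidazol-2-yl}carbamate (racemic) | COC1=C(OC)C(O)(C(=C)Cc2c(Cc3ccc(OC)cc3)nc(NC(=O)OC(C)(C)C)n2C)C1=O | intermediate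
15 | tert-butyl N-{5-[(3Z)-3-hydroxy-4,5-dimethoxy-2-methylidene-6-oxohexa-3,5-dien-1-yl]-4-(4-methoxybenzyl)-1-methylimidazol-2-yl}carbamate (dienylketene) | O=C=C(OC)/C(OC)=C(/O)C(=C)Cc1c(Cc2ccc(OC)cc2)nc(NC(=O)OC(C)(C)C)n1C | intermediate
16 | tert-butyl N-{5-[(2-hydroxy-3,4-dimethoxy-5-oxocyclohexa-1,3-dien-1-yl)methyl]-4-(4-methoxybenzyl)-1-methylimidazol-2-yl}carbamate | COC1=C(OC)C(O)=C(Cc2c(Cc3ccc(OC)cc3)nc(NC(=O)OC(C)(C)C)n2C)CC1=O | intermediate
17 | tert-butyl N-{5-[(2,5-dihydroxy-3,4-dimethoxyphenyl)methyl]-4-(4-methoxybenzyl)-1-methylimidazol-2-yl}carbamate | COc1ccc(Cc2nc(NC(=O)OC(C)(C)C)n(C)c2Cc2cc(O)c(OC)c(OC)c2O)cc1 | intermediate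
18 | 2-amino-5-[(2,5-dihydroxy-3,4-dimethoxyphenyl)methyl]-4-(4-methoxybenzyl)-1-methylimidazole | COc1ccc(Cc2nc(N)n(C)c2Cc2cc(O)c(OC)c(OC)c2O)cc1 | intermediate
19 | 1-methylparabanic acid (1-methylimidazolidine-2,4,5-trione) | CN1C(=O)NC(=O)C1=O | starting material
20 | bis(trimethylsilyl) ether of 18 | COc1ccc(Cc2nc(N)n(C)c2Cc2cc(O[Si](C)(C)C)c(OC)c(OC)c2O[Si](C)(C)C)cc1 | intermediate
21 | 1-methyl-4-(trimethylsilyloxy)imidazole-2,5-dione (O-silyl imidate of 19) | CN1C(=O)N=C(O[Si](C)(C)C)C1=O | intermediate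
22 | bis(trimethylsilyl) ether of naamidine E | COc1ccc(Cc2nc(NC3=NC(=O)N(C)C3=O)n(C)c2Cc2cc(O[Si](C)(C)C)c(OC)c(OC)c2O[Si](C)(C)C)cc1 | intermediate
23 | naamidine E, 4-({5-[(2,5-dihydroxy-3,4-dimethoxyphenyl)methyl]-4-(4-methoxybenzyl)-1-methylimidazol-2-yl}amino)-1-methylimidazole-2,5-dione | COc1ccc(Cc2nc(NC3=NC(=O)N(C)C3=O)n(C)c2Cc2cc(O)c(OC)c(OC)c2O)cc1 | target

**Count**

Total steps: 9. Longest linear sequence: 9 steps (1 → 23).

**Steps most likely to fail**

Step 6. The lithiated carbamate may interfere: the dianion may be poorly soluble, the nitrogen anion may compete for the squarate, or the Boc group may be transferred to carbon, so that little 14 forms. The fallback replaces the carbamate by a mask with neither an N–H nor a carbonyl group. It sets out from 9 and comes back to the route at 18. Paal–Knorr condensation of 9 with hexane-2,5-dione (TsOH cat., PhMe, water removal) should give 5-(2-bromoprop-2-en-1-yl)-2-(2,5-dimethylpyrrol-1-yl)-4-(4-methoxybenzyl)-1-methylimidazole F1. t-BuLi (2 equiv, THF, −78 °C) should convert it into the alkenyllithium F2, which adds to 11 to give the pyrrole-masked hydroxycyclobutenone F3. Heating as in step 7 should lead through the pyrrole-masked dienylketene F4 and the pyrrole-masked cyclohexadienone F5 to the pyrrole-masked hydroquinone F6. NH2OH·HCl and Et3N in aqueous ethanol at reflux under argon should then release amine 18.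

Step 7. The hydroxyl may rotate inward during ring opening and trap the ketene as a 5H-furan-2-one, or the hydroquinone may oxidise during heating. The fallback caps the tertiary hydroxyl before thermolysis, which blocks lactonisation and delivers a less oxidisable mono-ether. It sets out from 14 and comes back at 17. N-(Trimethylsilyl)imidazole (CH2Cl2, rt) should give the cyclobutenone trimethylsilyl ether F7. Heating in degassed toluene should pass through the silyloxy dienylketene F8 and the silyloxy cyclohexadienone F9 to the mono-silylated hydroquinone F10, silylated at the oxygen ortho to the benzylic carbon. Methanol containing a little citric acid should then remove the silyl group to give 17.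

Step 9. Prolonged heating of the free amine may oxidise the hydroquinone or leave the condensation incomplete when the phenols are only transiently silylated. The fallback runs the endgame on a discretely protected hydroquinone. It sets out from 17 and comes back at 23. TBSCl and imidazole in DMF should give the bis(tert-butyldimethylsilyl) ether carbamate F11. TFA in CH2Cl2 at 0 °C followed by NaHCO3 should cleave only the Boc group and give the bis(tert-butyldimethylsilyl) ether amine F12. Condensation with silyl imidate 21 (from 19 and BSA) in toluene at 110 °C should give bis(tert-butyldimethylsilyl) naamidine E F13. HF·pyridine in THF should then release 23.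

**Further compounds**

F1 | step 6 | 5-(2-bromoprop-2-en-1-yl)-2-(2,5-dimethylpyrrol-1-yl)-4-(4-methoxybenzyl)-1-methylimidazole | COc1ccc(Cc2nc(-n3c(C)ccc3C)n(C)c2CC(Br)=C)cc1
F2 | step 6 | 2-(2,5-dimethylpyrrol-1-yl)-5-(2-lithioprop-2-en-1-yl)-4-(4-methoxybenzyl)-1-methylimidazole | COc1ccc(Cc2nc(-n3c(C)ccc3C)n(C)c2CC([Li])=C)cc1
F3 | step 6 | 4-{3-[2-(2,5-dimethylpyrrol-1-yl)-4-(4-methoxybenzyl)-1-methylimidazol-5-yl]prop-1-en-2-yl}-4-hydroxy-2,3-dimethoxycyclobut-2-en-1-one (racemic) | COC1=C(OC)C(O)(C(=C)Cc2c(Cc3ccc(OC)cc3)nc(-n3c(C)ccc3C)n2C)C1=O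
F4 | step 6 | (4Z)-6-{[2-(2,5-dimethylpyrrol-1-yl)-4-(4-methoxybenzyl)-1-methylimidazol-5-yl]methyl}-5-hydroxy-2,3-dimethoxyhepta-1,2,4,6-tetraen-1-one (dienylketene) | O=C=C(OC)/C(OC)=C(/O)C(=C)Cc1c(Cc2ccc(OC)cc2)nc(-n2c(C)ccc2C)n1C
F5 | step 6 | 5-{[2-(2,5-dimethylpyrrol-1-yl)-4-(4-methoxybenzyl)-1-methylimidazol-5-yl]methyl}-4-hydroxy-2,3-dimethoxycyclohexa-2,4-dien-1-one | COC1=C(OC)C(O)=C(Cc2c(Cc3ccc(OC)cc3)nc(-n3c(C)ccc3C)n2C)CC1=O
F6 | step 6 | 2-{[2-(2,5-dimethylpyrrol-1-yl)-4-(4-methoxybenzyl)-1-methylimidazol-5-yl]methyl}-5,6-dimethoxybenzene-1,4-diol | COc1ccc(Cc2nc(-n3c(C)ccc3C)n(C)c2Cc2cc(O)c(OC)c(OC)c2O)cc1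
F7 | step 7 | tert-butyl N-{5-[2-(2,3-dimethoxy-4-oxo-1-(trimethylsilyloxy)cyclobut-2-en-1-yl)prop-2-en-1-yl]-4-(4-methoxybenzyl)-1-methylimidazol-2-yl}carbamate (racemic) | COC1=C(OC)C(O[Si](C)(C)C)(C(=C)Cc2c(Cc3ccc(OC)cc3)nc(NC(=O)OC(C)(C)C)n2C)C1=O
F8 | step 7 | tert-butyl N-{5-[(3Z)-4,5-dimethoxy-2-methylidene-6-oxo-3-(trimethylsilyloxy)hexa-3,5-dien-1-yl]-4-(4-methoxybenzyl)-1-methylimidazol-2-yl}carbamate (silyloxy dienylketene) | O=C=C(OC)/C(OC)=C(/O[Si](C)(C)C)C(=C)Cc1c(Cc2ccc(OC)cc2)nc(NC(=O)OC(C)(C)C)n1C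
F9 | step 7 | tert-butyl N-{5-[(3,4-dimethoxy-5-oxo-2-(trimethylsilyloxy)cyclohexa-1,3-dien-1-yl)methyl]-4-(4-methoxybenzyl)-1-methylimidazol-2-yl}carbamate | COC1=C(OC)C(O[Si](C)(C)C)=C(Cc2c(Cc3ccc(OC)cc3)nc(NC(=O)OC(C)(C)C)n2C)CC1=O
F10 | step 7 | tert-butyl N-{5-[(5-hydroxy-3,4-dimethoxy-2-(trimethylsilyloxy)phenyl)methyl]-4-(4-methoxybenzyl)-1-methylimidazol-2-yl}carbamate | COc1ccc(Cc2nc(NC(=O)OC(C)(C)C)n(C)c2Cc2cc(O)c(OC)c(OC)c2O[Si](C)(C)C)cc1
F11 | step 9 | tert-butyl N-{5-[(2,5-bis(tert-butyldimethylsilyloxy)-3,4-dimethoxyphenyl)methyl]-4-(4-methoxybenzyl)-1-methylimidazol-2-yl}carbamate | COc1ccc(Cc2nc(NC(=O)OC(C)(C)C)n(C)c2Cc2cc(O[Si](C)(C)C(C)(C)C)c(OC)c(OC)c2O[Si](C)(C)C(C)(C)C)cc1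
F12 | step 9 | 2-amino-5-[(2,5-bis(tert-butyldimethylsilyloxy)-3,4-dimethoxyphenyl)methyl]-4-(4-methoxybenzyl)-1-methylimidazole | COc1ccc(Cc2nc(N)n(C)c2Cc2cc(O[Si](C)(C)C(C)(C)C)c(OC)c(OC)c2O[Si](C)(C)C(C)(C)C)cc1
F13 | step 9 | bis(tert-butyldimethylsilyl) ether of naamidine E | COc1ccc(Cc2nc(NC3=NC(=O)N(C)C3=O)n(C)c2Cc2cc(O[Si](C)(C)C(C)(C)C)c(OC)c(OC)c2O[Si](C)(C)C(C)(C)C)cc1
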